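(All runs were computed with made-up constants; scatter was added.)

- East, your one earlier run at 22 mM, is the flask to read; the four new flasks differ from it in the charge of substrate, c.

| flask | substrate | remark | time |
|---|---|---|---|
| east | 22 mM | run made earlier |  |
| alder | 20 mM |  | 25 min |
| ash | 30 mM |  | 25 min |
| birch | 10 mM |  | 25 min |
| maple | 80 mM |  | 25 min |

- east (time / min: target / %, substrate / %): 1.33: 50.4, 12.1; 2.50: 58.1, 9.5; 4.00: 65.7, 9.1; 5.00: 68.9, 8.3; 6.00: 71.3, 8.1; 8.00: 74.0, 8.0

(standard deviation of a reading: 0.5 percentage points)

- a reading or a percentage of target counts all its forms, free or not

- all flasks from highest to lowest amount of target, in percent of the substrate charged, at 25 min (alder / ash / birch / maple)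
- the same order at 80 s (alder / ash / birch / maple)
- the amount of target, in percent of the substrate charged of the flask you put first, at 25 min
- the amount of target, in percent of the substrate charged of the flask you put last, at 25 min

- Work with the fraction that is not target. From 6.00 min to 8.00 min east's substrate moves 0.1 percentage points, inside the scatter, while target gains more, 2.7 points.
- I read that as free target standing at one concentration, the surplus leaving as a solid form that the percentage still counts. What balances a fixed concentration should then be a fixed amount in mM, not a fixed percentage, while solid is present.
- East's gains over equal steps, 5.6 points then 2.7 points, shrink with a half-life near 1.90 min, far shorter than 25 min. Summing that tail leaves east a fraction 23.5 %, a reading that carries the scatter.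
- Define W, the amount in mM that stays out of target at the end (the mother-liquor loss): W = 5.17 mM.
- Two amounts remain, W and c, and the fraction left is W/c. From 1 - W/c I reckon target at maple 93.5 %, ash 82.8 %, alder 74.2 % and birch 48.3 % at 25 min, and keep that order at 80 s.
- The forecast, against my order, gave birch > alder > ash > maple at 25 min and birch > alder > ash > maple at 80 s, with 90 % (81 % to 98 %) first and 23 % (18 % to 26 %) last: “The stall suggests something limiting is used up”.
- The flasks give maple > ash > alder > birch at 25 min, maple 93.6 % and birch 49.0 %, and maple > ash > alder > birch at 80 s. Ten times as long leaves maple at 93.6 %.

    substrate ⇌ target (K = 2.60, k = 0.0368 /s)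
    crystals ⇌ target, rate k2*(cs2 - [target]) while solid is left; crystals form when [target] > cs2 (solubility = 3.90 mM, k = 0.0415 /s)
    substrate ⇌ isomer of the product (K = 2.40, k = 0.0378 /s)

- The part that is not target comes to 5.11 mM in maple and 5.10 mM in birch. Take W out of ash's 30 mM and you get 82.8 % of target; ash stands at 83.0 %.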